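**Retrosynthetic overview**

1. Target 30 ⇒ cis-β-hydroxy acid 28 (oxetan-2-one closed last by carboxyl activation) ⇒ hydrindene aldehyde 23 ⇒ Diels–Alder of the 1-vinylcyclopentene 21 with acrolein (bonds C5–C6 and C7–C7a; C7a set by substrate control, C7 by equilibration).
2. Diene 21 ⇒ ring-closing enyne metathesis of the 1,6-enyne 20 ⇒ Evans syn aldol of alkynoyl imide 16 with acrolein (C1–C2 bond, both stereocentres).
3. Imide 16 ⇒ alkyne 8 ⇒ α-quaternary aldehyde 7 ⇒ ring contraction of epoxide 6 ⇒ cycloheptene 5 ⇒ acyclic diene 4 from mesityl oxide.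
4. Order of ring formation: cycloheptene (sacrificial, step 3) → oxirane (step 4) → trimethylcyclohexane by contraction (step 5) → cyclopentene (step 12) → cyclohexene (step 13) → oxetan-2-one (step 18).
5. Enabling feature: in 6 the oxirane spans C1 (tertiary, methyl-bearing, so its C–O bond breaks selectively) and C7 (one H). The ring bond C6–C7 is the only C–C bond able to shift to C1, so C7 is extruded as the formyl carbon (later alkene carbon C4 of the hydrindene) and C1 becomes the quaternary stereocentre.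

Key step: step 5

Remark on locants: hydrindene names use C1 (O-bearing CH), C2 (carboxyl-bearing CH), C3 (CH2), C3a=C4 (alkene; C4 carries the cyclohexyl group), C5, C6 (CH2), C7 (CH bearing the one-carbon substituent), C7a (ring-fusion CH). Where a name and a SMILES string should differ, the SMILES string is meant.

Assumption: the facial sense of the Shi epoxidation of 5 is taken from the spiro transition-state model that holds for 1-substituted cycloalkenes; the L-fructose-derived ketone would give the mirror-image epoxide.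

Remark on numbering: metal alkoxides or enolates that are only protonated on aqueous work-up, and fleeting species (betaines, carbenes, metallacycles), are not numbered.

**Route**

Step 1
Reactants: 1 4-methylpent-3-en-2-one (mesityl oxide); 2 pent-4-en-1-ylmagnesium bromide
Product: 3 4,4-dimethylnon-8-en-2-one
Conditions: CuBr·SMe2 (5 mol %), THF, −30 → 0 °C; aq. NH4Cl
Reagents that add atoms: none
Why: Copper-catalysed conjugate (1,4-) addition of the Grignard reagent to the β,β-dimethyl enone creates the gem-dimethyl carbon; no stereocentre is formed.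

Step 2
Reactants: 3 4,4-dimethylnon-8-en-2-one
Product: 4 2,4,4-trimethylnona-1,8-diene
Conditions: Ph3PCH3Br, KOtBu, THF, 0 → 23 °C
Reagents that add atoms: methyltriphenylphosphonium bromide, C[P+](c1ccccc1)(c1ccccc1)c1ccccc1.[Br-]
Why: Wittig methylenation of an unhindered methyl ketone gives the 1,1-disubstituted alkene needed for ring closure; no stereocentre.

Step 3
Reactants: 4 2,4,4-trimethylnona-1,8-diene
Product: 5 1,6,6-trimethylcyclohept-1-ene
Conditions: (H2IMes)(PCy3)Cl2Ru=CHPh (second-generation Grubbs catalyst, 2 mol %), CH2Cl2 (0.02 M), 40 °C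
Reagents that add atoms: none
Why: Ring-closing olefin metathesis between the 1,1-disubstituted and the monosubstituted alkene should close the seven-membered ring as its trisubstituted alkene, helped by the gem-dimethyl group and driven by loss of ethene.

Step 4
Reactants: 5 1,6,6-trimethylcyclohept-1-ene
Product: 6 (1S,7R)-1,3,3-trimethyl-8-oxabicyclo[5.1.0]octane
Conditions: Shi ketone from D-fructose (1,2:4,5-di-O-isopropylidene-β-D-erythro-hexo-2,3-diulo-2,6-pyranose, 30 mol %), KHSO5 (as 2KHSO5·KHSO4·K2SO4), K2CO3, Bu4NHSO4 (cat.), MeCN/CH2(OMe)2/aq. Na2B4O7 buffer, 0 °C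
Reagents that add atoms: potassium peroxymonosulfate, [K+].[O-]S(=O)(=O)OO
Why: Shi asymmetric epoxidation: the chiral dioxirane delivers oxygen through a spiro transition state with the ring hydrogen in the crowded quadrant, which should set C1 (S) and C7 (R) of the cis-fused epoxide in one event.

Step 5
Reactants: 6 (1S,7R)-1,3,3-trimethyl-8-oxabicyclo[5.1.0]octane
Product: 7 (1R)-1,3,3-trimethylcyclohexane-1-carbaldehyde
Conditions: MeAl(OC6H2-4-Br-2,6-tBu2)2 (20 mol %), CH2Cl2, −78 → −20 °C
Reagents that add atoms: none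
Why: The bulky, oxophilic aluminium aryloxide binds the oxirane oxygen, the C1–O bond at the tertiary methyl-bearing carbon lengthens, and the ring bond C6–C7 migrates to C1 on the face opposite the leaving oxygen while C7–O–Al collapses to the formyl group; this is a Meinwald-type semipinacol rearrangement whose closest known class is the conversion of 1-alkylcycloalkene oxides into 1-alkylcycloalkanecarbaldehydes by methylaluminium bis(aryloxides). No ring is closed: the oxirane opens and the seven-membered carbocycle contracts to the six-membered one by a suprafacial 1,2-shift of a ring carbon. The single new stereocentre, the quaternary carbon, is controlled by the C1 configuration of 6 through inversion (anti migration), so (1S,7R)-6 should give (R)-7 and the catalyst-derived C–O stereochemistry is traded for the all-carbon centre. The step needs C–O cleavage at C1 only (secured by the tertiary versus secondary oxirane carbon), ring-carbon rather than hydride migration (the very bulky aluminium alkoxide is expected to favour the rotamer with the ring bond, not C7–H, aligned with the breaking bond, and only one ring carbon can migrate) and a concerted course without a free cation (low temperature, non-polar solvent). The aldehyde has no α-hydrogen, so the stereocentre is fixed for the rest of the route, and the extruded carbon is exactly the one that becomes alkene carbon C4.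

Step 6
Reactants: 7 (1R)-1,3,3-trimethylcyclohexane-1-carbaldehyde
Product: 8 (1R)-1-ethynyl-1,3,3-trimethylcyclohexane
Conditions: MeC(O)C(N2)P(O)(OMe)2, K2CO3, MeOH, 0 → 23 °C
Reagents that add atoms: dimethyl (1-diazo-2-oxopropyl)phosphonate, CC(=O)C(=[N+]=[N-])P(=O)(OC)OC
Why: Ohira–Bestmann (Seyferth–Gilbert) homologation: the diazomethylphosphonate anion adds to the aldehyde, phosphate is eliminated and the alkylidene carbene gives the terminal alkyne by 1,2-hydrogen shift; with no α-hydrogen the quaternary centre cannot epimerise.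

Step 7
Reactants: 8 (1R)-1-ethynyl-1,3,3-trimethylcyclohexane; 9 oxetane
Product: 11 5-[(1R)-1,3,3-trimethylcyclohexyl]pent-4-yn-1-ol, via lithium acetylide 10 (not isolated)
Conditions: n-BuLi, THF, −78 °C; then BF3·OEt2, 9, −78 → 0 °C
Reagents that add atoms: none
Why: Alkylation of the lithium acetylide with BF3-activated oxetane (SN2 opening at a methylene carbon) adds the three carbons that become C3, C2 and the carboxyl carbon.

Step 8
Reactants: 11 5-[(1R)-1,3,3-trimethylcyclohexyl]pent-4-yn-1-ol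
Product: 13 5-[(1R)-1,3,3-trimethylcyclohexyl]pent-4-ynoic acid, via alkynal 12 (not isolated)
Conditions: TEMPO (10 mol %), PhI(OAc)2 (2.2 equiv), MeCN/H2O, 23 °C
Reagents that add atoms: water, O
Why: TEMPO-catalysed oxidation with PhI(OAc)2 as terminal oxidant takes the primary alcohol through the aldehyde hydrate to the acid without touching the alkyne.

Step 9
Reactants: 13 5-[(1R)-1,3,3-trimethylcyclohexyl]pent-4-ynoic acid; 14 (4S)-4-benzyl-1,3-oxazolidin-2-one
Product: 16 (4S)-4-benzyl-3-{5-[(1R)-1,3,3-trimethylcyclohexyl]pent-4-ynoyl}-1,3-oxazolidin-2-one, via mixed pivalic anhydride 15 (not isolated)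
Conditions: t-BuCOCl, Et3N, THF, −20 °C; then 14, LiCl, 23 °C
Reagents that add atoms: none
Why: N-Acylation of the oxazolidinone through the mixed pivalic anhydride is the standard entry to the Evans imide; the auxiliary stereocentre is bought.

Step 10
Reactants: 16 (4S)-4-benzyl-3-{5-[(1R)-1,3,3-trimethylcyclohexyl]pent-4-ynoyl}-1,3-oxazolidin-2-one; 17 prop-2-enal (acrolein)
Product: 19 (4S)-4-benzyl-3-[(2S,3R)-3-hydroxy-2-{3-[(1R)-1,3,3-trimethylcyclohexyl]prop-2-yn-1-yl}pent-4-enoyl]-1,3-oxazolidin-2-one, via boron enolate 18 (not isolated)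
Conditions: Bu2BOTf, iPr2NEt, CH2Cl2, −78 → 0 °C; 17, −78 → 0 °C; then pH 7 buffer, MeOH, H2O2, 0 °C
Reagents that add atoms: none
Why: Evans syn aldol reaction: the Z-boron enolate reacts with acrolein through a closed chair-like transition state on the enolate face away from the benzyl group, which should give the (2S,3R) syn adduct, that is, the future C2 and C1 with the cis relationship the β-lactone needs.

Step 11
Reactants: 19 (4S)-4-benzyl-3-[(2S,3R)-3-hydroxy-2-{3-[(1R)-1,3,3-trimethylcyclohexyl]prop-2-yn-1-yl}pent-4-enoyl]-1,3-oxazolidin-2-one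
Product: 20 (4S)-4-benzyl-3-[(2S,3R)-3-{[tert-butyl(dimethyl)silyl]oxy}-2-{3-[(1R)-1,3,3-trimethylcyclohexyl]prop-2-yn-1-yl}pent-4-enoyl]-1,3-oxazolidin-2-one
Conditions: t-BuMe2SiOTf, 2,6-lutidine, CH2Cl2, −78 → 0 °C
Reagents that add atoms: tert-butyldimethylsilyl trifluoromethanesulfonate, CC(C)(C)[Si](C)(C)OS(=O)(=O)C(F)(F)F
Why: Silylation with the silyl triflate protects the secondary alcohol against retro-aldol cleavage and acylation and makes it the bulky group that later steers the cycloaddition.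

Step 12
Reactants: 20 (4S)-4-benzyl-3-[(2S,3R)-3-{[tert-butyl(dimethyl)silyl]oxy}-2-{3-[(1R)-1,3,3-trimethylcyclohexyl]prop-2-yn-1-yl}pent-4-enoyl]-1,3-oxazolidin-2-one
Product: 21 (4S)-4-benzyl-3-{[(1S,2R)-2-{[tert-butyl(dimethyl)silyl]oxy}-4-{1-[(1R)-1,3,3-trimethylcyclohexyl]ethenyl}cyclopent-3-en-1-yl]carbonyl}-1,3-oxazolidin-2-one
Conditions: (H2IMes)(PCy3)Cl2Ru=CHPh (second-generation Grubbs catalyst, 10 mol %), ethene (1 atm), toluene, 80 °C
Reagents that add atoms: none
Why: Ring-closing enyne metathesis of the 1,6-enyne (exo mode) should form the cyclopentene and move the terminal methylene onto the alkyne carbon next to the quaternary centre, giving the 2,3-disubstituted 1,3-diene with both stereocentres untouched; ethene keeps a small methylidene available for the hindered alkyne.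

Step 13
Reactants: 21 (4S)-4-benzyl-3-{[(1S,2R)-2-{[tert-butyl(dimethyl)silyl]oxy}-4-{1-[(1R)-1,3,3-trimethylcyclohexyl]ethenyl}cyclopent-3-en-1-yl]carbonyl}-1,3-oxazolidin-2-one; 17 prop-2-enal (acrolein)
Product: 23 (4S)-4-benzyl-3-{[(1R,2S,7R,7aS)-1-{[tert-butyl(dimethyl)silyl]oxy}-7-formyl-4-[(1R)-1,3,3-trimethylcyclohexyl]-2,3,5,6,7,7a-hexahydro-1H-inden-2-yl]carbonyl}-1,3-oxazolidin-2-one, via cis aldehyde 22 (not isolated)
Conditions: 17 (5 equiv), BHT (cat.), toluene, 90 °C, sealed tube; evaporate; then DBU (0.2 equiv), CH2Cl2, 23 °C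
Reagents that add atoms: none
Why: Diels–Alder reaction followed by base equilibration: the acrolein β-carbon bonds to the unsubstituted diene terminus (larger HOMO coefficient, least hindered) so the formyl-bearing carbon ends next to C7a, the dienophile approaches the cyclopentene face anti to the silyloxy and acyl groups and so sets C7a (S), and DBU equilibrates C7 through the enolate to the pseudo-equatorial formyl isomer trans to the C7a–C1 bond, so that the endo adduct 22 and the exo adduct converge on 23.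

Step 14
Reactants: 23 (4S)-4-benzyl-3-{[(1R,2S,7R,7aS)-1-{[tert-butyl(dimethyl)silyl]oxy}-7-formyl-4-[(1R)-1,3,3-trimethylcyclohexyl]-2,3,5,6,7,7a-hexahydro-1H-inden-2-yl]carbonyl}-1,3-oxazolidin-2-one
Product: 24 (4S)-4-benzyl-3-{[(1R,2S,7R,7aS)-1-{[tert-butyl(dimethyl)silyl]oxy}-7-(hydroxymethyl)-4-[(1R)-1,3,3-trimethylcyclohexyl]-2,3,5,6,7,7a-hexahydro-1H-inden-2-yl]carbonyl}-1,3-oxazolidin-2-one
Conditions: NaBH4, THF/MeOH, −40 °C
Reagents that add atoms: none
Why: Chemoselective hydride reduction of the aldehyde by NaBH4 at low temperature, where the imide and the silyl ether should be inert; no stereocentre changes.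

Step 15
Reactants: 24 (4S)-4-benzyl-3-{[(1R,2S,7R,7aS)-1-{[tert-butyl(dimethyl)silyl]oxy}-7-(hydroxymethyl)-4-[(1R)-1,3,3-trimethylcyclohexyl]-2,3,5,6,7,7a-hexahydro-1H-inden-2-yl]carbonyl}-1,3-oxazolidin-2-one
Product: 25 [(1R,2S,7R,7aS)-2-{[(4S)-4-benzyl-2-oxo-1,3-oxazolidin-3-yl]carbonyl}-1-{[tert-butyl(dimethyl)silyl]oxy}-4-[(1R)-1,3,3-trimethylcyclohexyl]-2,3,5,6,7,7a-hexahydro-1H-inden-7-yl]methyl butanoate
Conditions: (PrCO)2O, Et3N, DMAP (cat.), CH2Cl2, 0 °C
Reagents that add atoms: butanoic anhydride, CCCC(=O)OC(=O)CCC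
Why: DMAP-catalysed acylation of the primary alcohol installs the butanoate; the only other hydroxyl is silylated.

Step 16
Reactants: 25 [(1R,2S,7R,7aS)-2-{[(4S)-4-benzyl-2-oxo-1,3-oxazolidin-3-yl]carbonyl}-1-{[tert-butyl(dimethyl)silyl]oxy}-4-[(1R)-1,3,3-trimethylcyclohexyl]-2,3,5,6,7,7a-hexahydro-1H-inden-7-yl]methyl butanoate
Product: 26 [(1R,2S,7R,7aS)-2-{[(4S)-4-benzyl-2-oxo-1,3-oxazolidin-3-yl]carbonyl}-1-hydroxy-4-[(1R)-1,3,3-trimethylcyclohexyl]-2,3,5,6,7,7a-hexahydro-1H-inden-7-yl]methyl butanoate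
Conditions: HF·pyridine, pyridine, THF, 0 → 23 °C
Reagents that add atoms: none
Why: Fluoride-mediated desilylation (Si–F bond formation) frees the C1 hydroxyl under conditions to which the ester and the imide should be stable.

Step 17
Reactants: 26 [(1R,2S,7R,7aS)-2-{[(4S)-4-benzyl-2-oxo-1,3-oxazolidin-3-yl]carbonyl}-1-hydroxy-4-[(1R)-1,3,3-trimethylcyclohexyl]-2,3,5,6,7,7a-hexahydro-1H-inden-7-yl]methyl butanoate
Product: 28 (1R,2S,7R,7aS)-7-[(butanoyloxy)methyl]-1-hydroxy-4-[(1R)-1,3,3-trimethylcyclohexyl]-2,3,5,6,7,7a-hexahydro-1H-indene-2-carboxylic acid, via lithium peroxycarboxylate 27 (not isolated)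
Conditions: LiOH, H2O2, THF/H2O, 0 °C; aq. Na2SO3; then 1 M HCl to pH 2
Reagents that add atoms: hydrogen peroxide, OO
Why: Hydroperoxide cleavage of the Evans imide: the α-effect nucleophile LiOOH attacks the exocyclic imide carbonyl much faster than the butanoate ester, and sulfite reduces the peroxy acid to the acid; C2 should not epimerise at 0 °C.

Step 18
Reactants: 28 (1R,2S,7R,7aS)-7-[(butanoyloxy)methyl]-1-hydroxy-4-[(1R)-1,3,3-trimethylcyclohexyl]-2,3,5,6,7,7a-hexahydro-1H-indene-2-carboxylic acid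
Product: 30 [(1R,2S,7R,7aS)-1-hydroxy-4-[(1R)-1,3,3-trimethylcyclohexyl]-2,3,5,6,7,7a-hexahydro-1H-indene-2-carboxylic acid 1,2-lactone-7-yl]methyl butanoate (CNP0144861.2), via acyl phosphinate 29 (not isolated)
Conditions: (2-oxo-1,3-oxazolidin-3-yl)2P(O)Cl (BOPCl), Et3N, CH2Cl2, 23 °C
Reagents that add atoms: none
Why: β-Lactonisation by carboxyl activation: the acyl phosphinate is attacked by the cis C1 hydroxyl (4-exo-trig), so both stereocentres are retained and only the cis-fused oxetan-2-one can form.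

**Compound list**

1 | 4-methylpent-3-en-2-one (mesityl oxide) | CC(=O)C=C(C)C | starting material
2 | pent-4-en-1-ylmagnesium bromide | C=CCCC[Mg]Br | starting material
3 | 4,4-dimethylnon-8-en-2-one | CC(=O)CC(C)(C)CCCC=C | intermediate
4 | 2,4,4-trimethylnona-1,8-diene | C=C(C)CC(C)(C)CCCC=C | intermediate
5 | 1,6,6-trimethylcyclohept-1-ene | CC1=CCCCC(C)(C)C1 | intermediate
6 | (1S,7R)-1,3,3-trimethyl-8-oxabicyclo[5.1.0]octane | CC1(C)CCC[C@H]2O[C@@]2(C)C1 | intermediate
7 | (1R)-1,3,3-trimethylcyclohexane-1-carbaldehyde | O=C[C@]1(C)CCCC(C)(C)C1 | intermediate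
8 | (1R)-1-ethynyl-1,3,3-trimethylcyclohexane | C#C[C@]1(C)CCCC(C)(C)C1 | intermediate
9 | oxetane | C1COC1 | starting material
10 | lithium [(1R)-1,3,3-trimethylcyclohexyl]ethynide | [Li]C#C[C@]1(C)CCCC(C)(C)C1 | intermediate
11 | 5-[(1R)-1,3,3-trimethylcyclohexyl]pent-4-yn-1-ol | OCCCC#C[C@]1(C)CCCC(C)(C)C1 | intermediate
12 | 5-[(1R)-1,3,3-trimethylcyclohexyl]pent-4-ynal | O=CCCC#C[C@]1(C)CCCC(C)(C)C1 | intermediate
13 | 5-[(1R)-1,3,3-trimethylcyclohexyl]pent-4-ynoic acid | OC(=O)CCC#C[C@]1(C)CCCC(C)(C)C1 | intermediate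
14 | (4S)-4-benzyl-1,3-oxazolidin-2-one | O=C1N[C@@H](Cc2ccccc2)CO1 | starting material
15 | 2,2-dimethylpropanoic 5-[(1R)-1,3,3-trimethylcyclohexyl]pent-4-ynoic anhydride | CC(C)(C)C(=O)OC(=O)CCC#C[C@]1(C)CCCC(C)(C)C1 | intermediate
16 | (4S)-4-benzyl-3-{5-[(1R)-1,3,3-trimethylcyclohexyl]pent-4-ynoyl}-1,3-oxazolidin-2-one | O=C(CCC#C[C@]1(C)CCCC(C)(C)C1)N1[C@@H](Cc2ccccc2)COC1=O | intermediate
17 | prop-2-enal (acrolein) | C=CC=O | starting material
18 | (Z)-dibutylboron enolate of 16 | CCCCB(CCCC)O/C(=C\CC#C[C@]1(C)CCCC(C)(C)C1)N1[C@@H](Cc2ccccc2)COC1=O | intermediate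
19 | (4S)-4-benzyl-3-[(2S,3R)-3-hydroxy-2-{3-[(1R)-1,3,3-trimethylcyclohexyl]prop-2-yn-1-yl}pent-4-enoyl]-1,3-oxazolidin-2-one | C=C[C@@H](O)[C@H](CC#C[C@]1(C)CCCC(C)(C)C1)C(=O)N1[C@@H](Cc2ccccc2)COC1=O | intermediate
20 | (4S)-4-benzyl-3-[(2S,3R)-3-{[tert-butyl(dimethyl)silyl]oxy}-2-{3-[(1R)-1,3,3-trimethylcyclohexyl]prop-2-yn-1-yl}pent-4-enoyl]-1,3-oxazolidin-2-one | C=C[C@@H](O[Si](C)(C)C(C)(C)C)[C@H](CC#C[C@]1(C)CCCC(C)(C)C1)C(=O)N1[C@@H](Cc2ccccc2)COC1=O | intermediate
21 | (4S)-4-benzyl-3-{[(1S,2R)-2-{[tert-butyl(dimethyl)silyl]oxy}-4-{1-[(1R)-1,3,3-trimethylcyclohexyl]ethenyl}cyclopent-3-en-1-yl]carbonyl}-1,3-oxazolidin-2-one | C=C([C@]3(C)CCCC(C)(C)C3)C1=C[C@@H](O[Si](C)(C)C(C)(C)C)[C@@H](C(=O)N2[C@@H](Cc4ccccc4)COC2=O)C1 | intermediate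
22 | (4S)-4-benzyl-3-{[(1R,2S,7S,7aS)-1-{[tert-butyl(dimethyl)silyl]oxy}-7-formyl-4-[(1R)-1,3,3-trimethylcyclohexyl]-2,3,5,6,7,7a-hexahydro-1H-inden-2-yl]carbonyl}-1,3-oxazolidin-2-one | O=C[C@H]1CCC([C@]2(C)CCCC(C)(C)C2)=C2C[C@H](C(=O)N3[C@@H](Cc4ccccc4)COC3=O)[C@H](O[Si](C)(C)C(C)(C)C)[C@H]21 | intermediate
23 | (4S)-4-benzyl-3-{[(1R,2S,7R,7aS)-1-{[tert-butyl(dimethyl)silyl]oxy}-7-formyl-4-[(1R)-1,3,3-trimethylcyclohexyl]-2,3,5,6,7,7a-hexahydro-1H-inden-2-yl]carbonyl}-1,3-oxazolidin-2-one | O=C[C@@H]1CCC([C@]2(C)CCCC(C)(C)C2)=C2C[C@H](C(=O)N3[C@@H](Cc4ccccc4)COC3=O)[C@H](O[Si](C)(C)C(C)(C)C)[C@H]21 | intermediate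
24 | (4S)-4-benzyl-3-{[(1R,2S,7R,7aS)-1-{[tert-butyl(dimethyl)silyl]oxy}-7-(hydroxymethyl)-4-[(1R)-1,3,3-trimethylcyclohexyl]-2,3,5,6,7,7a-hexahydro-1H-inden-2-yl]carbonyl}-1,3-oxazolidin-2-one | OC[C@@H]1CCC([C@]2(C)CCCC(C)(C)C2)=C2C[C@H](C(=O)N3[C@@H](Cc4ccccc4)COC3=O)[C@H](O[Si](C)(C)C(C)(C)C)[C@H]21 | intermediate
25 | [(1R,2S,7R,7aS)-2-{[(4S)-4-benzyl-2-oxo-1,3-oxazolidin-3-yl]carbonyl}-1-{[tert-butyl(dimethyl)silyl]oxy}-4-[(1R)-1,3,3-trimethylcyclohexyl]-2,3,5,6,7,7a-hexahydro-1H-inden-7-yl]methyl butanoate | CCCC(=O)OC[C@@H]1CCC([C@]2(C)CCCC(C)(C)C2)=C2C[C@H](C(=O)N3[C@@H](Cc4ccccc4)COC3=O)[C@H](O[Si](C)(C)C(C)(C)C)[C@H]21 | intermediate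
26 | [(1R,2S,7R,7aS)-2-{[(4S)-4-benzyl-2-oxo-1,3-oxazolidin-3-yl]carbonyl}-1-hydroxy-4-[(1R)-1,3,3-trimethylcyclohexyl]-2,3,5,6,7,7a-hexahydro-1H-inden-7-yl]methyl butanoate | CCCC(=O)OC[C@@H]1CCC([C@]2(C)CCCC(C)(C)C2)=C2C[C@H](C(=O)N3[C@@H](Cc4ccccc4)COC3=O)[C@H](O)[C@H]21 | intermediate
27 | lithium (1R,2S,7R,7aS)-7-[(butanoyloxy)methyl]-1-hydroxy-4-[(1R)-1,3,3-trimethylcyclohexyl]-2,3,5,6,7,7a-hexahydro-1H-indene-2-carboperoxoate | CCCC(=O)OC[C@@H]1CCC([C@]2(C)CCCC(C)(C)C2)=C2C[C@H](C(=O)O[O-])[C@H](O)[C@H]21.[Li+] | intermediate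
28 | (1R,2S,7R,7aS)-7-[(butanoyloxy)methyl]-1-hydroxy-4-[(1R)-1,3,3-trimethylcyclohexyl]-2,3,5,6,7,7a-hexahydro-1H-indene-2-carboxylic acid | CCCC(=O)OC[C@@H]1CCC([C@]2(C)CCCC(C)(C)C2)=C2C[C@H](C(=O)O)[C@H](O)[C@H]21 | intermediate
29 | mixed anhydride of 28 with bis(2-oxo-1,3-oxazolidin-3-yl)phosphinic acid | CCCC(=O)OC[C@@H]1CCC([C@]2(C)CCCC(C)(C)C2)=C2C[C@H](C(=O)OP(=O)(N3CCOC3=O)N3CCOC3=O)[C@H](O)[C@H]21 | intermediate
30 | CNP0144861.2: butanoate of the (1R,2S,7R,7aS) hydroxymethyl hydrindene whose C1–O and C2–C(=O) are joined as a cis-fused oxetan-2-one, with the (1R)-1,3,3-trimethylcyclohexyl group on C4 | CCCC(=O)OC[C@@H]1CCC([C@]2(C)CCCC(C)(C)C2)=C2C[C@@H]3C(=O)O[C@@H]3[C@H]21 | target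

**Step count and risks**

Total step count: 18. Longest linear sequence: 18 (1 → 30; all steps lie on one line, the branches are commercial reagents only).

The three steps most likely to fail:

Step 5 (key step). What may go wrong: hydride migration instead of ring-carbon migration, and partial ionisation to a free tertiary cation that erodes the enantiomeric purity. The fallback sets out from 5 and comes back at 7 by a two-stage halohydrin semipinacol contraction. Alkene 5 would be epoxidised with the L-fructose-derived enantiomer of the Shi ketone to (1R,7S)-1,3,3-trimethyl-8-oxabicyclo[5.1.0]octane F1. MgBr2·OEt2 in toluene should open it at the tertiary carbon with inversion to bromomagnesium (1S,2S)-2-bromo-2,4,4-trimethylcycloheptan-1-olate F2. In the diequatorial conformer of this trans halohydrin only the ring bond C1–C7 is antiperiplanar to the C–Br bond, so warming should expel bromide with ring-carbon migration (second inversion) and give 7; a hydride shift is stereoelectronically excluded.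

Step 12. What may go wrong: no productive engagement of the neopentyl-type alkyne by the ruthenium carbene, so that the catalyst is used up in alkene self-metathesis or the reaction stops after an open-chain cross-metathesis with ethene. The fallback sets out from 20 and comes back at 21, with no new compound on the way (F0). It is a skeletal cycloisomerisation with a carbophilic π-acid, PtCl2 (5 mol %) in toluene at 80 °C. The metal activates the alkyne directly, the pendant alkene attacks to give a cyclopropyl platinum carbene, and single C–C cleavage should lead to the same 1-vinylcyclopentene, so the hindered carbon never has to take part in a bimolecular metathesis event.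

Step 13. What may go wrong: sluggish cycloaddition of the twisted 2,3-disubstituted diene with competing acrolein polymerisation, and incomplete face discrimination at the temperature needed. The fallback sets out from 21 and comes back at 23, with no new compound on the way (F0). It uses iminium-ion catalysis at or below room temperature: acrolein is activated by a chiral imidazolidinone salt (5-benzyl-2-tert-butyl-3-methylimidazolidin-4-one·CF3CO2H, the enantiomer whose shielded face reinforces attack anti to the silyloxy group) in MeCN/H2O, followed by the same DBU equilibration. LUMO lowering replaces heat, and catalyst control is added to substrate control.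

Further compounds

F1 | step 5 | (1R,7S)-1,3,3-trimethyl-8-oxabicyclo[5.1.0]octane | CC1(C)CCC[C@@H]2O[C@]2(C)C1
F2 | step 5 | bromomagnesium (1S,2S)-2-bromo-2,4,4-trimethylcycloheptan-1-olate | CC1(C)CCC[C@H](O[Mg]Br)[C@@](C)(Br)C1
F0 | step 12 | none | none
F0 | step 13 | none | none
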